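**Retrosynthetic overview**

- Longipinane numbering: C1 ketone, C2=C3 (methyl on C3), cyclobutane C4–C5–C11–C10 (methyl on C10), six-membered ring C1–C2–C3–C4–C5–C11, seven-membered ring C5–C6(gem-dimethyl)–C7–C8–C9–C10–C11. The route rests on one feature: these fifteen carbons are an unbroken farnesane chain, closed at C5–C6 and cross-linked at C5–C11 and C4–C10 around the cyclobutane.
- Late stage: O7 methacrylate and O9 angelate off → trans-diol 11 ← hydroxyl-directed reduction of β-hydroxy ketone 10 ← conjugate borylation/oxidation at C9 of enone 8 ← IBX on the 7-alcohol 6 ← enzymatic C7–H hydroxylation of enone 5 ← allylic oxidation at C1 of α-longipinene 4.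
- Core: 4 ← (2E,6E)-farnesyl diphosphate 3 by one terpene-synthase cation–olefin cascade ← farnesol 1.
- Ring order, all in step 3: eleven-membered ring by C5–C6, then the six- and seven-membered rings together by C5–C11, last the cyclobutane by C4–C10.

Key step: step 3

**Assumptions**

- The synthase is taken to deliver the dextrorotatory (1R,2S,7R,8R) antipode of 4, which maps onto the 4R,5S,10R,11R cage of the target; this is to be checked by optical rotation and enantioselective GC against an authentic sample before the route continues.
- Compound 6 is drawn as the 7β-alcohol; either C7 epimer serves, because C7 becomes a carbonyl carbon in step 6.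
- The (R,SP) antipode of the Josiphos ligand is written in step 7; the antipode actually used is the one found to place boron on the α face of C9.

**Route**

Step 1
Reactants: 1 (2E,6E)-farnesol
Product: 2 (2E,6E)-farnesyl bromide
Conditions: PBr3 (0.4 equiv), Et2O, −10 °C; used crude
Reagents that add atoms: phosphorus tribromide, BrP(Br)Br
Why: SN2 displacement on the phosphite ester of a primary allylic alcohol should give the bromide without allylic transposition at low temperature, with both E alkenes untouched and no stereocentre involved.

Step 2
Reactants: 2 (2E,6E)-farnesyl bromide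
Product: 3 (2E,6E)-farnesyl diphosphate (handled as the trisammonium salt, drawn as the free acid)
Conditions: (Bu4N)3HP2O7 (2 equiv), MeCN, rt; Dowex 50W-X8 (NH4+ form); cellulose chromatography, iPrOH/aq NH4OH
Reagents that add atoms: tris(tetrabutylammonium) hydrogen diphosphate, CCCC[N+](CCCC)(CCCC)CCCC.CCCC[N+](CCCC)(CCCC)CCCC.CCCC[N+](CCCC)(CCCC)CCCC.OP(=O)([O-])OP(=O)([O-])[O-]
Why: SN2 displacement of the primary allylic bromide by the diphosphate trianion in dry acetonitrile is the standard preparation of allylic diphosphates and should keep the 2E geometry.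

Step 3
Reactants: 3 (2E,6E)-farnesyl diphosphate
Product: 4 (+)-α-longipinene, (1R,2S,7R,8R)-2,6,6,9-tetramethyltricyclo[5.4.0.0(2,8)]undec-9-ene
Conditions: recombinant α-longipinene synthase (EC 4.2.3.80, conifer enzyme, His-tagged, purified from E. coli), MgCl2, DTT, HEPES pH 7.5, glycerol, pentane overlay, 30 °C; AgNO3-impregnated SiO2 chromatography
Reagents that add atoms: none
Why: Magnesium-assisted loss of diphosphate and rotation through the tertiary allylic (nerolidyl) diphosphate give the cisoid allyl cation, after which the enzyme runs its native cascade; the reaction type is the cation–olefin polycyclisation of a class-one sesquiterpene synthase, and this substrate/product pair is the one such synthases are known for. The distal C6=C7 alkene attacks C5 through C6 (bond C5–C6, 11-endo macrocyclisation), a 1,3-hydride shift from C5 to C7 regenerates an allyl cation over C5–C4–C3, and the C10=C11 alkene attacks C5 through C11 (bond C5–C11, a transannular closure that is 6-exo for ring C1–C2–C3–C4–C5–C11 and 7-endo for ring C5–C6–C7–C8–C9–C10–C11), leaving a tertiary cation at C10. The C3=C4 alkene then attacks C10 through C4 (bond C4–C10, 4-exo closure of the cyclobutane C4–C5–C11–C10), and removal of a C2 proton by the active-site base leaves the C2=C3 alkene. The four stereocentres C4, C5, C10 and C11 arise together: the tricyclic cage allows only one relative configuration, and the absolute sense is fixed by the chiral fold in which the pocket holds the chain. The selectivities needed are attack of C10 on C4 instead of C3 (the five-membered longibornyl alternative that ends in longifolene) and loss of the C2 proton instead of a C3-methyl proton; nothing in the substrate secures them, only the active-site contour does, so co-formed sesquiterpenes are expected and are removed on AgNO3-impregnated silica.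

Step 4
Reactants: 4 (+)-α-longipinene
Product: 5 longipin-2-en-1-one (cage of 4 retained)
Conditions: Rh2(cap)4 (dirhodium tetrakis(caprolactamate), 1 mol%), tBuOOH (70% aq, 5 equiv), K2CO3 (0.5 equiv), CH2Cl2, rt
Reagents that add atoms: tert-butyl hydroperoxide, CC(C)(C)OO
Why: This is the radical allylic oxidation (H-abstraction by tert-butylperoxyl, mixed peroxide, loss of tert-butanol) that turns α-pinene into verbenone, and it should act at C1 because C1 is the only allylic ring methylene, the C3 methyl reacts more slowly and the bridgehead C4–H cannot give an allyl radical; the cage stereocentres are not touched.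

Step 5
Reactants: 5 longipin-2-en-1-one
Product: 6 7β-hydroxylongipin-2-en-1-one
Conditions: P450 BM3 (CYP102A1) variant from an F87A-based active-site library, chosen by screening for C7 oxidation, clarified E. coli lysate, NADP+ (cat.), phosphite dehydrogenase, Na2HPO3, air, potassium phosphate buffer pH 8.0, 2% DMSO, 25 °C
Reagents that add atoms: dioxygen, O=O
Why: Enzymatic C–H hydroxylation by hydrogen abstraction and oxygen rebound with retention is well precedented for a methylene flanked by a gem-dimethyl quaternary carbon at the end remote from the carbonyl (ring A of drimane and labdane lactones with variants of this enzyme), which is the situation of C7 next to C6 here, the electron-poor C2=C3 enone should resist epoxidation, and only site selectivity against C8 is required because the C7 configuration is erased in step 6.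

Step 6
Reactants: 6 7β-hydroxylongipin-2-en-1-one
Product: 8 longipina-2,8-diene-1,7-dione, via longipin-2-ene-1,7-dione 7 (not isolated)
Conditions: IBX (3 equiv), DMSO, 75 °C
Reagents that add atoms: none
Why: IBX oxidises the alcohol to ketone 7 and at this temperature dehydrogenates it through its enol (IBX ketone dehydrogenation), which can only give the C8=C9 enone because C6 is quaternary, while the C1 ketone cannot be desaturated further since its other α-carbon C11 is a cyclobutane bridgehead; no stereocentre is formed.

Step 7
Reactants: 8 longipina-2,8-diene-1,7-dione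
Product: 10 9α-hydroxylongipin-2-ene-1,7-dione, via 9α-(pinacolboryl)longipin-2-ene-1,7-dione 9 (not isolated)
Conditions: CuCl (5 mol%), (R)-1-[(SP)-2-(diphenylphosphino)ferrocenyl]ethyldicyclohexylphosphine (Josiphos, 6 mol%), NaOtBu (10 mol%), B2pin2 (1.2 equiv), MeOH (2 equiv), THF, rt; then NaBO3·4H2O, THF/H2O, rt
Reagents that add atoms: sodium perborate, [Na+].[Na+].O[B-]1(O)OO[B-](O)(O)OO1 (oxygen of 10); bis(pinacolato)diboron, CC1(C)OB(OC1(C)C)B2OC(C)(C)C(C)(C)O2 (boryl group of 9 only)
Why: Copper-catalysed asymmetric β-borylation of a cyclic enone (copper boryl 1,4-addition, protonation of the copper enolate by methanol) followed by perborate oxidation with retention should give the β-hydroxy ketone, with the chiral ligand relied on to place boron on the α face of C9 (9R) because the two faces differ only remotely (C4 versus C11 of the cyclobutane), and with the C2=C3 enone left alone because its β-carbon is fully substituted.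

Step 8
Reactants: 10 9α-hydroxylongipin-2-ene-1,7-dione
Product: 11 7β,9α-dihydroxylongipin-2-en-1-one
Conditions: Me4NBH(OAc)3 (5 equiv), MeCN/AcOH 1:1, −25 °C
Reagents that add atoms: none
Why: In the Evans–Saksena reduction the 9α-hydroxyl binds boron and delivers hydride within the molecule to the α face of the C7 carbonyl, so the new hydroxyl should be β and trans to O9 (7R), and the C1 enone is spared because triacetoxyborohydride does not reduce a ketone that lacks a neighbouring hydroxyl.

Step 9
Reactants: 11 7β,9α-dihydroxylongipin-2-en-1-one; 12 angelic acid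
Product: 13 9α-angeloyloxy-7β-hydroxylongipin-2-en-1-one
Conditions: 12 (1.2 equiv), 2,4,6-trichlorobenzoyl chloride (1.2 equiv), Et3N, toluene, rt; then 11, toluene, 70 °C
Reagents that add atoms: none
Why: Yamaguchi-type mixed-anhydride esterification without a nucleophilic catalyst should keep the Z geometry of the angelate and acylate at the angeloyl carbonyl (the aroyl carbonyl is shielded by two ortho chlorines), and O9 is expected to react first because its neighbour C10 has two substituents tied back in the cyclobutane whereas O7 sits beside the gem-dimethyl carbon C6; no stereocentre is affected.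

Step 10
Reactants: 13 9α-angeloyloxy-7β-hydroxylongipin-2-en-1-one; 14 methacrylic anhydride
Product: 15 (4R,5S,7R,9R,10R,11R)-9α-angeloyloxy-7β-methacryloyloxylongipin-2-en-1-one (CNP0317071.1)
Conditions: 14 (3 equiv), DMAP (0.3 equiv), Et3N, BHT (trace), CH2Cl2, 0 °C to rt
Reagents that add atoms: none
Why: DMAP-catalysed acylation through the N-acylpyridinium ion should esterify the remaining hindered secondary hydroxyl with retention at C7 (O-acylation), and the low temperature with a radical inhibitor should keep the angelate Z and the methacrylate unpolymerised.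

**Compound list**

1 | (2E,6E)-farnesol | CC(C)=CCC/C(C)=C/CC/C(C)=C/CO | starting material
2 | (2E,6E)-farnesyl bromide | CC(C)=CCC/C(C)=C/CC/C(C)=C/CBr | intermediate
3 | (2E,6E)-farnesyl diphosphate (free acid drawn) | CC(C)=CCC/C(C)=C/CC/C(C)=C/COP(=O)(O)OP(=O)(O)O | intermediate
4 | (+)-α-longipinene, (1R,2S,7R,8R) | C1CC[C@@]2(C)[C@@H]3CC=C(C)[C@H]2[C@@H]3C1(C)C | intermediate
5 | longipin-2-en-1-one | C1CC[C@@]2(C)[C@@H]3C(=O)C=C(C)[C@H]2[C@@H]3C1(C)C | intermediate
6 | 7β-hydroxylongipin-2-en-1-one | O[C@@H]1CC[C@@]2(C)[C@@H]3C(=O)C=C(C)[C@H]2[C@@H]3C1(C)C | intermediate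
7 | longipin-2-ene-1,7-dione (formed in step 6, not isolated) | O=C1CC[C@@]2(C)[C@@H]3C(=O)C=C(C)[C@H]2[C@@H]3C1(C)C | intermediate
8 | longipina-2,8-diene-1,7-dione | O=C1C=C[C@@]2(C)[C@@H]3C(=O)C=C(C)[C@H]2[C@@H]3C1(C)C | intermediate
9 | 9α-(4,4,5,5-tetramethyl-1,3,2-dioxaborolan-2-yl)longipin-2-ene-1,7-dione (formed in step 7, not isolated) | O=C1C[C@@H](B4OC(C)(C)C(C)(C)O4)[C@@]2(C)[C@@H]3C(=O)C=C(C)[C@H]2[C@@H]3C1(C)C | intermediate
10 | 9α-hydroxylongipin-2-ene-1,7-dione | O=C1C[C@@H](O)[C@@]2(C)[C@@H]3C(=O)C=C(C)[C@H]2[C@@H]3C1(C)C | intermediate
11 | 7β,9α-dihydroxylongipin-2-en-1-one | O[C@@H]1C[C@@H](O)[C@@]2(C)[C@@H]3C(=O)C=C(C)[C@H]2[C@@H]3C1(C)C | intermediate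
12 | angelic acid, (Z)-2-methylbut-2-enoic acid | C/C=C(/C)C(=O)O | starting material
13 | 9α-angeloyloxy-7β-hydroxylongipin-2-en-1-one | O[C@@H]1C[C@@H](OC(=O)/C(C)=C\C)[C@@]2(C)[C@@H]3C(=O)C=C(C)[C@H]2[C@@H]3C1(C)C | intermediate
14 | methacrylic anhydride | C=C(C)C(=O)OC(=O)C(C)=C | starting material
15 | (4R,5S,7R,9R,10R,11R)-9α-angeloyloxy-7β-methacryloyloxylongipin-2-en-1-one | C=C(C)C(=O)O[C@@H]1C[C@@H](OC(=O)/C(C)=C\C)[C@@]2(C)[C@@H]3C(=O)C=C(C)[C@H]2[C@@H]3C1(C)C | target

**Totals**

Total step count: 10. Longest linear sequence: 10 steps (1 to 15).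

**Steps most likely to fail**

Step 5. The enzyme may oxidise the more exposed C8 methylene or the C3 methyl instead of C7, that is, site selectivity may be lost in the pocket. The fallback sets out from 5 and comes back at 11, and runs the oxygen relay from the other neopentyl methylene, so that only one of C7 and C9 has to be addressable by a hydroxylase. A variant selected for C9 oxidation should give 9α-hydroxylongipin-2-en-1-one F1 (either C9 epimer serves). IBX in DMSO at 75 °C should take it through longipin-2-ene-1,9-dione F2 to longipina-2,7-diene-1,9-dione F3. Copper/Josiphos borylation with B2pin2, with the ligand antipode that attacks the β face of C7, should give 7β-(pinacolboryl)longipin-2-ene-1,9-dione F4, which perborate oxidises to 7β-hydroxylongipin-2-ene-1,9-dione F5. Me4NBH(OAc)3 in MeCN/AcOH then delivers hydride from O7 to the β face of C9 and should give 11.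

Step 7. The bulky copper–boryl complex may fail to engage the neopentyl β-carbon C9, or may discriminate poorly between its two nearly equivalent faces. The fallback sets out from 8 and comes back at 10, and forms the C9–O bond by oxygen conjugate addition instead of borylation. Weitz–Scheffer epoxidation (tBuOOH, DBU, CH2Cl2) attacks the C8=C9 enone in preference to the fully β-substituted C2=C3 enone and should give 8α,9α-epoxylongipin-2-ene-1,7-dione F6. Face selectivity is then substrate-controlled, and the α-epoxide has to be separated from any β-isomer. SmI2 in THF/MeOH at −90 °C cleaves the C8–O bond of the α,β-epoxy ketone reductively and should give 10.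

Step 9. The two hydroxyls of 11 may acylate at similar rates, giving a mixture of mono- and diesters. If O7 turns out to be the faster one, the two acylations are simply run in the reverse order. If neither is distinguished, the fallback sets out from 10 and comes back at 15, and differentiates the oxygens within the molecule. Evans–Tishchenko reduction of 10 with pent-4-enal and catalytic SmI2 in THF at −10 °C transfers hydride from the O9 hemiacetal to C7 and should give 7β-hydroxy-9α-(pent-4-enoyloxy)longipin-2-en-1-one F7, with O9 acylated and the new 7β-hydroxyl free. Methacrylic anhydride 14 with DMAP and Et3N should give 7β-methacryloyloxy-9α-(pent-4-enoyloxy)longipin-2-en-1-one F8. Iodine in THF/H2O removes the pentenoate by iodolactonisation, leaving the electron-poor methacrylate and enone alkenes alone, and should give 9α-hydroxy-7β-methacryloyloxylongipin-2-en-1-one F9. Angeloylation of F9 with the mixed anhydride of 12 and 2,4,6-trichlorobenzoyl chloride in toluene at 70 °C (BHT present) should give 15.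

**Further compounds**

F1 | step 5 | 9α-hydroxylongipin-2-en-1-one | C1C[C@@H](O)[C@@]2(C)[C@@H]3C(=O)C=C(C)[C@H]2[C@@H]3C1(C)C
F2 | step 5 | longipin-2-ene-1,9-dione | C1CC(=O)[C@@]2(C)[C@@H]3C(=O)C=C(C)[C@H]2[C@@H]3C1(C)C
F3 | step 5 | longipina-2,7-diene-1,9-dione | C1=CC(=O)[C@@]2(C)[C@@H]3C(=O)C=C(C)[C@H]2[C@@H]3C1(C)C
F4 | step 5 | 7β-(4,4,5,5-tetramethyl-1,3,2-dioxaborolan-2-yl)longipin-2-ene-1,9-dione | CC1(C)OB(OC1(C)C)[C@@H]2CC(=O)[C@@]3(C)[C@@H]4C(=O)C=C(C)[C@H]3[C@@H]4C2(C)C
F5 | step 5 | 7β-hydroxylongipin-2-ene-1,9-dione | O[C@@H]1CC(=O)[C@@]2(C)[C@@H]3C(=O)C=C(C)[C@H]2[C@@H]3C1(C)C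
F6 | step 7 | 8α,9α-epoxylongipin-2-ene-1,7-dione | O=C1[C@H]2O[C@H]2[C@@]3(C)[C@@H]4C(=O)C=C(C)[C@H]3[C@@H]4C1(C)C
F7 | step 9 | 7β-hydroxy-9α-(pent-4-enoyloxy)longipin-2-en-1-one | O[C@@H]1C[C@@H](OC(=O)CCC=C)[C@@]2(C)[C@@H]3C(=O)C=C(C)[C@H]2[C@@H]3C1(C)C
F8 | step 9 | 7β-methacryloyloxy-9α-(pent-4-enoyloxy)longipin-2-en-1-one | C=C(C)C(=O)O[C@@H]1C[C@@H](OC(=O)CCC=C)[C@@]2(C)[C@@H]3C(=O)C=C(C)[C@H]2[C@@H]3C1(C)C
F9 | step 9 | 9α-hydroxy-7β-methacryloyloxylongipin-2-en-1-one | C=C(C)C(=O)O[C@@H]1C[C@@H](O)[C@@]2(C)[C@@H]3C(=O)C=C(C)[C@H]2[C@@H]3C1(C)C
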